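**Retrosynthetic overview**
- The target is the 3β-angelate of 3β,4α,11-trihydroxyeudesm-6-en-8-one (5α-H, 10β-CH3). The C3–O acyl bond is cut last, giving the triol and purchased (Z)-2-methylbut-2-enoic acid.
- The C11 carbinol beside the C6=C7–C8=O enone is traced to a C7=C11 isopropylidene enone (oxygen ene reaction). The trans-3β,4α-diol is traced to a C3=C4 alkene (α-face osmylation, then oxidation and reduction at C3).
- The strategy rests on the C5–C10 fusion bond of the trans-decalin. With that bond cut, C1–C10 form a ten-membered ring carrying methyls on C4 and C10, the C8 ketone and the C7 isopropylidene, with E alkenes at C1=C10 and C4=C5: this is achiral germacrone.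
- Ring order: the ten-membered ring is bought; rings A and B are formed together by one transannular C5–C10 bond, made enantioselectively with a chiral proton source; no ring is formed afterwards.

Key step: step 1

Assumption: which antipode of the chiral acid leads into the (5R,10R) series cannot be predicted and is taken to be assigned in a first screen (both antipodes are equally accessible); germacrone and angelic acid are taken as commercial.

**Route**

Step 1
Reactants: 1 germacrone, (3E,7E)-3,7-dimethyl-10-(propan-2-ylidene)cyclodeca-3,7-dien-1-one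
Product: 2 (5R,10R)-eudesma-3,7(11)-dien-8-one (trans-decalin, 5α-H, 10β-CH3, C3=C4 alkene)
Conditions: confined chiral imidodiphosphorimidate acid [(3,3'-Ar2-BINOL)P(=NSO2CF3)]2NH (Ar = 3,5-(CF3)2C6H3, 5 mol%), CHCl3, 4 Å MS, −20 °C → 0 °C
Reagents that add atoms: none
Why: Proposed new method: the chiral acid, docked on the C8 carbonyl oxygen, should pass its proton to the outer face of C1 in one crossed chair–chair conformer; the developing tertiary C10 cation is taken up at once by C5 of the facing C4=C5 alkene (C5–C10 bond), and the tertiary C4 cation, paired with the confined anion, loses the axial 3α-H to give the C3=C4 alkene. The closest known reaction types are the acid-induced transannular cyclization of (E,E)-germacra-1(10),4-dienes to trans-eudesmanes, which is racemic or substrate-controlled, and enantioselective cation–olefin (polyene) cyclizations catalysed by confined imidodiphosphorimidate acids. The one new bond closes ring B in a 6-exo mode (C4 stays outside) and ring A in a 6-endo mode (C4 and C5 both inside) with respect to the nucleophilic C4=C5 alkene, each through a chair-like half-ring. C5 and C10 are set together: their trans relation (5α-H, 10β-CH3) follows from the antiperiplanar alignment across both E alkenes in the crossed conformer with syn methyls, and their absolute configuration from the catalyst, which must protonate only one of the two planar-chiral conformers while ring inversion keeps them in fast equilibrium (Curtin–Hammett funnelling of achiral material into one enantiomer). The step needs conformer selection, protonation at C1 rather than at the conjugated and deactivated C7=C11 alkene, and proton loss toward C3 rather than C15 or C5; the first rests on the carbonyl anchor in the chiral pocket, the second on the pre-folded and suitably polarised E,E-1,5-diene, and the third on the axial 3α-H lying parallel to the vacant C4 orbital on the open edge of ring A while 5-H is buried at the ring fusion.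

Step 2
Reactants: 2 (5R,10R)-eudesma-3,7(11)-dien-8-one
Product: 3 3α,4α-dihydroxyeudesm-7(11)-en-8-one (4β-CH3, 5α-H, 10β-CH3)
Conditions: OsO4 (2 mol%), NMO, acetone/H2O, 0 °C → rt
Reagents that add atoms: osmium tetroxide O=[Os](=O)(=O)=O; N-methylmorpholine N-oxide C[N+]1([O-])CCOCC1; water O
Why: Upjohn-type catalytic syn-dihydroxylation should occur only at the isolated trisubstituted C3=C4 alkene (the tetrasubstituted enone alkene C7=C11 is electron-poor and hindered) and from the α face opposite the axial 10β-methyl, which sets C3 (α-OH) and C4 (α-OH, β-CH3) together.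

Step 3
Reactants: 3 3α,4α-dihydroxyeudesm-7(11)-en-8-one
Product: 4 4α-hydroxyeudesm-7(11)-ene-3,8-dione
Conditions: SO3·pyridine, DMSO, Et3N, CH2Cl2, 0 °C → rt
Reagents that add atoms: none
Why: Parikh–Doering (activated-DMSO) oxidation converts the only secondary carbinol, C3–OH, into the ketone without touching the tertiary C4–OH or cleaving the glycol, which erases the unwanted 3α configuration while C4, C5 and C10 stay fixed.

Step 4
Reactants: 4 4α-hydroxyeudesm-7(11)-ene-3,8-dione
Product: 5 3β,4α-dihydroxyeudesm-7(11)-en-8-one
Conditions: NaBH4, MeOH/CH2Cl2 (1:1), −78 °C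
Reagents that add atoms: none
Why: Borohydride reduction under conditions known to favour saturated ketones over conjugated enones should reduce only the C3 ketone, the small hydride arriving axially from the α face (the β face is screened by the axial 4β- and 10β-methyl groups) to give the equatorial 3β-OH trans to the 4α-OH.

Step 5
Reactants: 5 3β,4α-dihydroxyeudesm-7(11)-en-8-one
Product: 7 3β,4α,11-trihydroxyeudesm-6-en-8-one, via 11-hydroperoxide 6 (not isolated)
Conditions: O2, tetraphenylporphyrin (cat.), visible light, CH2Cl2, 0 °C; then PPh3, rt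
Reagents that add atoms: dioxygen O=O
Why: The Schenck ene reaction of singlet oxygen with the ring-locked s-cis enone follows the geminal regioselectivity of α,β-unsaturated carbonyl compounds, oxygen bonding to the β-carbon C11 and the axial 6β-H on the group geminal to the carbonyl being abstracted so that the new C6=C7 alkene stays conjugated, and PPh3 then reduces the tertiary hydroperoxide to the carbinol; no stereocentre is formed or disturbed.

Step 6
Reactants: 7 3β,4α,11-trihydroxyeudesm-6-en-8-one; 8 angelic acid, (Z)-2-methylbut-2-enoic acid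
Product: 10 3β-angeloyloxy-4α,11-dihydroxyeudesm-6-en-8-one (target CNP0261892.1), via mixed anhydride 9 (not isolated)
Conditions: 8, 2,4,6-trichlorobenzoyl chloride, Et3N, toluene, rt; then 7, 80 °C
Reagents that add atoms: none
Why: Yamaguchi-type mixed-anhydride esterification without DMAP is an established way to transfer the angeloyl group without Z to E isomerisation; the alcohol attacks the unhindered angeloyl carbonyl of the anhydride, only the secondary equatorial 3β-OH reacts (the C4 and C11 hydroxyls are tertiary), and C3 keeps its configuration because its C–O bond is not broken.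

**Compound list**
1 | germacrone, (3E,7E)-3,7-dimethyl-10-(propan-2-ylidene)cyclodeca-3,7-dien-1-one | C/C1=C\CC/C(C)=C/CC(=C(C)C)C(=O)C1 | starting material
2 | (5R,10R)-eudesma-3,7(11)-dien-8-one (5α-H, 10β-CH3) | C1CC[C@]2(C)CC(=O)C(=C(C)C)C[C@H]2C=1C | intermediate
3 | 3α,4α-dihydroxyeudesm-7(11)-en-8-one | O[C@@H]1CC[C@]2(C)CC(=O)C(=C(C)C)C[C@H]2[C@]1(C)O | intermediate
4 | 4α-hydroxyeudesm-7(11)-ene-3,8-dione | O=C1CC[C@]2(C)CC(=O)C(=C(C)C)C[C@H]2[C@]1(C)O | intermediate
5 | 3β,4α-dihydroxyeudesm-7(11)-en-8-one | O[C@H]1CC[C@]2(C)CC(=O)C(=C(C)C)C[C@H]2[C@]1(C)O | intermediate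
6 | 11-hydroperoxy-3β,4α-dihydroxyeudesm-6-en-8-one | O[C@H]1CC[C@]2(C)CC(=O)C(C(C)(C)OO)=C[C@H]2[C@]1(C)O | intermediate (not isolated)
7 | 3β,4α,11-trihydroxyeudesm-6-en-8-one | O[C@H]1CC[C@]2(C)CC(=O)C(C(C)(C)O)=C[C@H]2[C@]1(C)O | intermediate
8 | angelic acid, (Z)-2-methylbut-2-enoic acid | C/C=C(/C)C(=O)O | starting material
9 | angelic 2,4,6-trichlorobenzoic anhydride | C/C=C(/C)C(=O)OC(=O)c1c(Cl)cc(Cl)cc1Cl | intermediate (not isolated)
10 | 3β-angeloyloxy-4α,11-dihydroxyeudesm-6-en-8-one (5α-H, 10β-CH3) | C/C=C(/C)C(=O)O[C@H]1CC[C@]2(C)CC(=O)C(C(C)(C)O)=C[C@H]2[C@]1(C)O | target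

Total step count: 6. Longest linear sequence: 6 steps (1 → 10).

**Steps most likely to fail**

Step 1. The risks are incomplete discrimination between the two interconverting conformers (low enantiomeric purity), proton loss toward C15 or C5 instead of C3, and later acid-induced migration of the C3=C4 alkene into the ring fusion. The fallback uses known chemistry, sets out from 1 and comes back at 3. Germacrone 1 is cyclised with an achiral acid (p-TsOH, CH2Cl2, 0 °C) to racemic trans-eudesma-3,7(11)-dien-8-one F1, freed from its alkene isomers on AgNO3-impregnated silica. OsO4/NMO then gives the racemic 3,4-cis-diol F2. Esterification of its C3 hydroxyl with (S)-2-methoxy-2-phenylacetic acid (DCC, DMAP, CH2Cl2) gives two diastereomers: the 3-O-[(S)-2-methoxy-2-phenylacetyl] ester of the wanted diol F3 and the corresponding ester of the mirror-image diol F4. These are separated by chromatography or crystallisation and assigned. LiOH in THF/H2O on F3 releases enantiopure 3.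

Step 5. The risks are sluggish oxygenation of the electron-poor enone, competing hydrogen abstraction from the C11 methyl groups with oxygen delivered to C7, and photodegradation on long irradiation. The fallback sets out from 5 and comes back at 7.
- Nucleophilic (Weitz–Scheffer) epoxidation with H2O2/NaOH in MeOH gives 7,11-epoxy-3β,4α-dihydroxyeudesman-8-one F5.
- Reductive opening of the Cα–O bond with SmI2 in THF/MeOH at −90 °C gives the aldol-type 3β,4α,11-trihydroxyeudesman-8-one F6.
- TMSOTf/Et3N in CH2Cl2 gives the persilylated enol ether 3β,4α,8,11-tetrakis(trimethylsilyloxy)eudesm-7-ene F7.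
- Saegusa–Ito oxidation with Pd(OAc)2 in MeCN can place the alkene only at C6=C7, because C10 bears no hydrogen, and gives 3β,4α,11-tris(trimethylsilyloxy)eudesm-6-en-8-one F8.
- Citric acid in MeOH removes the silyl ethers to give 7.

Step 6. The risks are slow acylation of the C3 hydroxyl next to the quaternary C4 and isomerisation of the activated angeloyl unit to the tigloyl (E) isomer. The fallback sets out from 7 and comes back at 10. Compound 7 is acylated with 2-[bis(2,2,2-trifluoroethoxy)phosphoryl]propanoic acid (DCC, CH2Cl2; ketene-type activation suits hindered alcohols) to the 3-O-{2-[bis(2,2,2-trifluoroethoxy)phosphoryl]propanoyl} ester F9. A Still–Gennari olefination (KN(SiMe3)2, 18-crown-6, THF, −78 °C, acetaldehyde) then builds the Z-trisubstituted alkene on the ester and gives 10.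

**Further compounds**
F1 | step 1 | racemic trans-eudesma-3,7(11)-dien-8-one | C1CC[C@]2(C)CC(=O)C(=C(C)C)C[C@H]2C=1C.C1CC[C@@]2(C)CC(=O)C(=C(C)C)C[C@@H]2C=1C
F2 | step 1 | racemic 3,4-cis-dihydroxyeudesm-7(11)-en-8-one (3α,4α relative) | O[C@@H]1CC[C@]2(C)CC(=O)C(=C(C)C)C[C@H]2[C@]1(C)O.O[C@H]1CC[C@@]2(C)CC(=O)C(=C(C)C)C[C@@H]2[C@@]1(C)O
F3 | step 1 | 3-O-[(S)-2-methoxy-2-phenylacetyl] ester of 3α,4α-dihydroxyeudesm-7(11)-en-8-one | CO[C@H](C(=O)O[C@@H]1CC[C@]2(C)CC(=O)C(=C(C)C)C[C@H]2[C@]1(C)O)c1ccccc1
F4 | step 1 | 3-O-[(S)-2-methoxy-2-phenylacetyl] ester of the mirror-image diol | CO[C@H](C(=O)O[C@H]1CC[C@@]2(C)CC(=O)C(=C(C)C)C[C@@H]2[C@@]1(C)O)c1ccccc1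
F5 | step 5 | 7,11-epoxy-3β,4α-dihydroxyeudesman-8-one (C7 epimers) | O[C@H]1CC[C@]2(C)CC(=O)C3(OC3(C)C)C[C@H]2[C@]1(C)O
F6 | step 5 | 3β,4α,11-trihydroxyeudesman-8-one (C7 epimers) | O[C@H]1CC[C@]2(C)CC(=O)C(C(C)(C)O)C[C@H]2[C@]1(C)O
F7 | step 5 | 3β,4α,8,11-tetrakis(trimethylsilyloxy)eudesm-7-ene | C[Si](C)(C)O[C@H]1CC[C@]2(C)CC(O[Si](C)(C)C)=C(C(C)(C)O[Si](C)(C)C)C[C@H]2[C@]1(C)O[Si](C)(C)C
F8 | step 5 | 3β,4α,11-tris(trimethylsilyloxy)eudesm-6-en-8-one | C[Si](C)(C)O[C@H]1CC[C@]2(C)CC(=O)C(C(C)(C)O[Si](C)(C)C)=C[C@H]2[C@]1(C)O[Si](C)(C)C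
F9 | step 6 | 3-O-{2-[bis(2,2,2-trifluoroethoxy)phosphoryl]propanoyl} ester of 3β,4α,11-trihydroxyeudesm-6-en-8-one | CC(C(=O)O[C@H]1CC[C@]2(C)CC(=O)C(C(C)(C)O)=C[C@H]2[C@]1(C)O)P(=O)(OCC(F)(F)F)OCC(F)(F)F
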